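Time is short in these flasks: at the first reading, 1.33 min, the dawn run has 66.8% of its substrate left and the winter run 38.3%.

| flask | substrate | coupling partner | second reagent | remark | time |
|---|---|---|---|---|---|
| dawn | 0.10 M | 0.30 equiv | 1.2 equiv | run made earlier |  |
| winter | 0.10 M | 1.2 equiv | 1.2 equiv | run made earlier |  |
| flask | 0.10 M | 0.600 equiv | 1.20 equiv |  | 2.0 h |

| run | time / min | intermediate / % | target / % | substrate / % |
|---|---|---|---|---|
| dawn | 1.33 | 8.3 | 3.4 | 66.8 |
| dawn | 3.00 | 5.8 | 2.9 | 50.5 |
| dawn | 8.00 | 0 | 4.1 | 25.2 |
| dawn | 20.0 | 0 | 3.3 | 8.4 |
| dawn | 50.0 | 0.8 | 4.0 | 0.8 |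
| dawn | 120 | 0 | 5.6 | 0 |
| winter | 1.33 | 29.5 | 7.6 | 38.3 |
| winter | 3.00 | 16.4 | 10.5 | 14.9 |
| winter | 8.00 | 1.8 | 14.8 | 3.4 |
| winter | 20.0 | 0 | 13.3 | 0 |
| winter | 50.0 | 0 | 15.9 | 0 |
| winter | 120 | 0.7 | 15.6 | 0.5 |

(each reading ± 1 percentage point)

- the numbers in the tables scatter by 1 percentage point (one standard deviation)

* the best time, 2.0 h at the latest, for intermediate, in min
* the amount of intermediate, in percent of the substrate charged, at that time

Dawn and winter have equal charges of substrate and second reagent and differ in coupling partner, 0.30 equiv against 1.2 equiv. Reckoned as first order in substrate, those first readings give losses of 0.303 min⁻¹ in dawn and 0.722 min⁻¹ in winter. A straight line through the two against equivalents of partner leaves 0.164 min⁻¹ that does not grow with partner, which we read as a side route. The remainder is the partner route, 0.279 min⁻¹ for the new flask. Both rates carry the same [substrate], so it cancels in their quotient; coupling partner and second reagent are used up as a flask runs, so we hold the quotient to the opening minutes. For the new flask this gives 1.70, and we call partner-route rate over side-route rate the route ratio, a selectivity factor. These are readings, with their scatter.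

At the first reading each run's own route ratio sends 77.3% of the lost substrate down the partner route in winter, more than the 46.0% in dawn. Dawn's charge of 0.30 equiv also covers less substrate than its share. So dawn ends with 5.6% of target and winter with 15.6%.

The forecast says 17% at 1.4 min, on the ground that “the peak comes early”.

The flask gives 16.5% at 1.26 min.

    substrate + second reagent → side product (k = 0.0220 L mol⁻¹ s⁻¹)
    intermediate → decomposed reagent (k = 0.0100 s⁻¹)
    substrate + coupling partner → intermediate (k = 0.110 L mol⁻¹ s⁻¹)
    second reagent + intermediate → target (k = 0.0230 L mol⁻¹ s⁻¹)

At that time 58.0% of the substrate remains and the side product stands at 14.0%. Intermediate, target and decomposed reagent together over side product come to 1.99, a little above the route ratio of 1.70. Scaled to the neighbouring flask with 2.40 equiv of coupling partner, the route ratio becomes 6.80, and at the end of that flask target and decomposed reagent over side product stand at 8.64.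

The runs were generated by integration with constants of no real substance, noise included.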